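**Retrosynthetic overview**
1. Target ⇐ terminal 1,2-diol (Corey–Winter): the vinyl group is what remains of C1–C2 of an epoxy alcohol.
2. Diol ⇐ (2R,3R)-epoxy alcohol + (E)-alkenylalane: the quaternary carbon is first made as a C–O stereocentre by Sharpless epoxidation (key step), then substituted with inversion by carbon.
3. Epoxy alcohol ⇐ (E)-allylic alcohol ⇐ terminal alkyne (carboalumination/CH2O) ⇐ directed syn-SN2′ of a butynyl Grignard on a 2-ethylidenecyclohexyl ester ⇐ (R)-2,2,3-trimethylcyclohexanone ⇐ 2-methylcyclohexenone.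
4. Alkenylalane ⇐ terminal alkyne ⇐ (S)-citronellal: CHO → C≡CH, then the prenyl end is turned into the two CH(Me)–C(=CH2) units by two Cu-catalysed SN2′ alkylations around a formaldehyde-ene homologation.
5. Rings: the single cyclohexene ring is bought as 2-methylcyclohex-2-enone and never opened; no ring is formed.

Assumption: the SMILES is read as side chain 2R,5S,6E,8S,11R,15R and ring 4R; the ligand enantiomer in each Cu-catalysed step is the one that gives the stated centre.

**Step 1**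
Reactants: 1 2-methylcyclohex-2-en-1-one
Product: 3 (3R)-2,2,3-trimethylcyclohexan-1-one, via aluminium enolate 2 (not isolated)
Conditions: Me3Al, CuTC (2 mol %), chiral phosphoramidite (4 mol %), Et2O, −30 °C; then MeLi, MeI, THF–DMPU, −30 °C → rt
Reagents that add atoms: trimethylaluminium C[Al](C)C; iodomethane CI
Why: Cu-catalysed asymmetric conjugate addition sets C3 (R) under ligand control, and the regiodefined enolate (as its ate complex) is C-methylated at C2, which is not stereogenic.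

**Step 2**
Reactants: 3 (3R)-2,2,3-trimethylcyclohexan-1-one
Product: 6 (3R,6E)-6-ethylidene-2,2,3-trimethylcyclohexan-1-one, via aldol adduct 4 (not isolated), via mesylate 5 (not isolated)
Conditions: LDA, THF, −78 °C; MeCHO; MsCl, −78 → 0 °C; DBU, rt
Reagents that add atoms: acetaldehyde CC=O
Why: directed aldol condensation at the only enolisable α-carbon, then E1cB loss of mesylate, gives the more stable (E)-enone.

**Step 3**
Reactants: 6 (3R,6E)-6-ethylidene-2,2,3-trimethylcyclohexan-1-one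
Product: 7 (1R,3R,6E)-6-ethylidene-2,2,3-trimethylcyclohexan-1-ol
Conditions: NaBH4, CeCl3·7H2O, MeOH, −40 °C
Reagents that add atoms: none
Why: Luche 1,2-reduction in which hydride adds axially, anti to the axial C2 methyl of the chair with equatorial C3-Me, so the equatorial (1R) alcohol cis to C3-Me forms (minor epimer removed by chromatography).

**Step 4**
Reactants: 7 (1R,3R,6E)-6-ethylidene-2,2,3-trimethylcyclohexan-1-ol
Product: 8 (1R,3R,6E)-6-ethylidene-2,2,3-trimethylcyclohexyl 2-(diphenylphosphanyl)benzoate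
Conditions: 2-(Ph2P)C6H4CO2H, DCC, DMAP (cat.), CH2Cl2, rt
Reagents that add atoms: 2-(diphenylphosphanyl)benzoic acid OC(=O)c1ccccc1P(c1ccccc1)c1ccccc1
Why: Steglich esterification with retention at C1 installs the phosphine-bearing leaving group for directed substitution.

**Step 5**
Reactants: 8 (1R,3R,6E)-6-ethylidene-2,2,3-trimethylcyclohexyl 2-(diphenylphosphanyl)benzoate; 9 4-bromo-1-(trimethylsilyl)but-1-yne
Product: 11 trimethyl{(5R)-5-[(4R)-3,3,4-trimethylcyclohex-1-en-1-yl]hex-1-yn-1-yl}silane, via Grignard reagent 10 (not isolated)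
Conditions: 9, Mg, Et2O; then 8, CuBr·SMe2 (0.5 equiv), Et2O, rt
Reagents that add atoms: none
Why: o-DPPB-directed copper-mediated allylic substitution in which phosphine-bound Cu delivers the alkyl group syn to the leaving group at the exocyclic γ-carbon (SN2′, the neopentyl α-carbon being blocked), so (1R) is relayed to the new (R) CH(Me) centre and the alkene moves into the ring.

**Step 6**
Reactants: 11 trimethyl{(5R)-5-[(4R)-3,3,4-trimethylcyclohex-1-en-1-yl]hex-1-yn-1-yl}silane
Product: 12 (4R)-1-[(2R)-hex-5-yn-2-yl]-3,3,4-trimethylcyclohex-1-ene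
Conditions: K2CO3, MeOH, rt
Reagents that add atoms: none
Why: base-mediated protodesilylation of the alkynylsilane, with nothing else affected.

**Step 7**
Reactants: 12 (4R)-1-[(2R)-hex-5-yn-2-yl]-3,3,4-trimethylcyclohex-1-ene
Product: 14 (2E,6R)-3-methyl-6-[(4R)-3,3,4-trimethylcyclohex-1-en-1-yl]hept-2-en-1-ol, via alkenylalane 13 (not isolated)
Conditions: Me3Al, Cp2ZrCl2 (25 mol %), CH2Cl2, 0 °C → rt; then n-BuLi, −78 °C; (CH2O)n, THF, rt
Reagents that add atoms: trimethylaluminium C[Al](C)C; paraformaldehyde (as formaldehyde) C=O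
Why: Negishi Zr-catalysed carboalumination adds Me and Al syn with Me at the internal carbon, and the alkenylalanate is hydroxymethylated with retention, giving only the (E)-trisubstituted allylic alcohol.

**Step 8**
Reactants: 14 (2E,6R)-3-methyl-6-[(4R)-3,3,4-trimethylcyclohex-1-en-1-yl]hept-2-en-1-ol
Product: 15 [(2R,3R)-3-methyl-3-{(3R)-3-[(4R)-3,3,4-trimethylcyclohex-1-en-1-yl]butyl}oxiran-2-yl]methanol
Conditions: Ti(OiPr)4 (10 mol %), D-(−)-DET (12 mol %), t-BuOOH, 4 Å MS, CH2Cl2, −20 °C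
Reagents that add atoms: tert-butyl hydroperoxide CC(C)(C)OO
Why: Sharpless asymmetric epoxidation, reagent-controlled by D-(−)-DET as in the geraniol series, gives the (2R,3R)-epoxide and so fixes the future quaternary carbon as a C–O stereocentre, while the ring alkene (no allylic OH) is untouched.

**Step 9**
Reactants: 16 (S)-citronellal
Product: 18 (3S)-3,7-dimethyloct-6-en-1-yne, via enol nonaflate 17 (not isolated)
Conditions: C4F9SO2F, P2-Et phosphazene base, DMF, 0 °C → rt
Reagents that add atoms: none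
Why: one-pot enol nonaflate formation and base-induced elimination turns CH2–CHO into C≡CH, leaving the β-stereocentre (no acidic H) untouched.

**Step 10**
Reactants: 18 (3S)-3,7-dimethyloct-6-en-1-yne
Product: 19 trimethyl[(3S)-3,7-dimethyloct-6-en-1-yn-1-yl]silane
Conditions: n-BuLi, THF, −78 °C; TMSCl
Reagents that add atoms: chlorotrimethylsilane C[Si](C)(C)Cl
Why: acetylide silylation masks the acidic C–H for the organometallic steps that follow.

**Step 11**
Reactants: 19 trimethyl[(3S)-3,7-dimethyloct-6-en-1-yn-1-yl]silane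
Product: 20 (2E,6S)-2,6-dimethyl-8-(trimethylsilyl)oct-2-en-7-yn-1-ol
Conditions: SeO2 (cat.), t-BuOOH, salicylic acid (cat.), CH2Cl2, rt
Reagents that add atoms: tert-butyl hydroperoxide CC(C)(C)OO
Why: SeO2-catalysed allylic oxidation (ene, then [2,3]-shift) is selective for the (E)-methyl of the trisubstituted alkene and gives the (E)-allylic alcohol.

**Step 12**
Reactants: 20 (2E,6S)-2,6-dimethyl-8-(trimethylsilyl)oct-2-en-7-yn-1-ol
Product: 21 [(3S,6E)-8-chloro-3,7-dimethyloct-6-en-1-yn-1-yl]trimethylsilane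
Conditions: NCS, Me2S, CH2Cl2, −20 → 0 °C
Reagents that add atoms: N-chlorosuccinimide O=C1CCC(=O)N1Cl
Why: Corey–Kim chlorination displaces the alkoxysulfonium by SN2 without allylic shift or loss of alkene geometry.

**Step 13**
Reactants: 21 [(3S,6E)-8-chloro-3,7-dimethyloct-6-en-1-yn-1-yl]trimethylsilane
Product: 22 trimethyl[(3S,6R)-3,6,7-trimethyloct-7-en-1-yn-1-yl]silane
Conditions: MeMgBr, CuTC (3 mol %), chiral phosphoramidite (3.3 mol %), CH2Cl2, −78 °C
Reagents that add atoms: methylmagnesium bromide C[Mg]Br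
Why: copper-catalysed asymmetric allylic alkylation in which ligand-controlled SN2′ delivery of Me to C6 of the β-methyl allylic chloride creates the (6R) centre and the isopropenyl group, the remote (3S) centre being a spectator.

**Step 14**
Reactants: 22 trimethyl[(3S,6R)-3,6,7-trimethyloct-7-en-1-yn-1-yl]silane
Product: 23 (4R,7S)-4,7-dimethyl-3-methylidene-9-(trimethylsilyl)non-8-yn-1-ol
Conditions: (CH2O)n, Me2AlCl, CH2Cl2, 0 °C → rt
Reagents that add atoms: paraformaldehyde (as formaldehyde) C=O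
Why: Lewis-acid-promoted carbonyl-ene reaction of formaldehyde with the 1,1-disubstituted alkene forms the C–C bond at the terminal CH2 and takes H from the methyl group rather than the hindered tertiary C–H, so the adjacent stereocentre is preserved.

**Step 15**
Reactants: 23 (4R,7S)-4,7-dimethyl-3-methylidene-9-(trimethylsilyl)non-8-yn-1-ol
Product: 24 [(3S,6R)-9-bromo-3,6-dimethyl-7-methylidenenon-1-yn-1-yl]trimethylsilane
Conditions: CBr4, PPh3, CH2Cl2, 0 °C
Reagents that add atoms: carbon tetrabromide BrC(Br)(Br)Br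
Why: Appel bromination of the primary alcohol under neutral conditions.

**Step 16**
Reactants: 25 (2E)-2-methylbut-2-en-1-ol
Product: 26 (2E)-1-chloro-2-methylbut-2-ene
Conditions: NCS, Me2S, CH2Cl2, −20 → 0 °C
Reagents that add atoms: N-chlorosuccinimide O=C1CCC(=O)N1Cl
Why: Corey–Kim chlorination gives the (E)-allylic chloride without isomerisation.

**Step 17**
Reactants: 24 [(3S,6R)-9-bromo-3,6-dimethyl-7-methylidenenon-1-yn-1-yl]trimethylsilane; 26 (2E)-1-chloro-2-methylbut-2-ene
Product: 29 (3S,6R,10R)-3,6,10,11-tetramethyl-7-methylidenedodec-11-en-1-yne, via Grignard reagent 27 (not isolated), via silyl alkyne 28 (not isolated)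
Conditions: 24, Mg, THF; then 26, CuTC (3 mol %), chiral phosphoramidite (3.3 mol %), CH2Cl2, −78 °C; then K2CO3, MeOH, rt
Reagents that add atoms: none
Why: copper-catalysed asymmetric allylic alkylation of the primary Grignard reagent on the β-methyl allylic chloride (SN2′) sets C10 (R) under ligand control and forms the terminal isopropenyl group, and methanolysis in the same pot frees the alkyne.

**Step 18**
Reactants: 15 [(2R,3R)-3-methyl-3-{(3R)-3-[(4R)-3,3,4-trimethylcyclohex-1-en-1-yl]butyl}oxiran-2-yl]methanol; 29 (3S,6R,10R)-3,6,10,11-tetramethyl-7-methylidenedodec-11-en-1-yne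
Product: 32 (2S,3R,4E,6S,9R,13R)-3,6,9,13,14-pentamethyl-10-methylidene-3-{(3R)-3-[(4R)-3,3,4-trimethylcyclohex-1-en-1-yl]butyl}pentadeca-4,14-diene-1,2-diol, via alkenylalane 30 (not isolated), via aluminium alkoxide 31 (not isolated)
Conditions: 29 (1.5 equiv), DIBAL-H, hexane, 50 °C; 15, DIBAL-H (1.0 equiv), CH2Cl2, −78 °C; combine, −78 → 0 °C; Rochelle salt
Reagents that add atoms: none
Why: Proposed new method: C3-selective, invertive opening of a 3,3-disubstituted 2,3-epoxy alcohol by an (E)-alkenyl(dialkyl)alane, in which the O-bound iBu2Al of 31 chelates the oxirane oxygen and weakens the bond to the fully substituted, cation-stabilising carbon while the sp2 carbon of the external alkenylalane 30 (from syn-hydroalumination) attacks that carbon from the back with retention of (E)-geometry, forming the C–C bond and the quaternary centre with inversion; the closest known reactions are the C3-selective openings of 2,3-epoxy alcohols by Me3Al and by dialkyl(alkynyl)alanes, which also build quaternary carbons, but this has not been shown for alkenylalanes at a fully substituted oxirane carbon.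

**Step 19**
Reactants: 32 (2S,3R,4E,6S,9R,13R)-3,6,9,13,14-pentamethyl-10-methylidene-3-{(3R)-3-[(4R)-3,3,4-trimethylcyclohex-1-en-1-yl]butyl}pentadeca-4,14-diene-1,2-diol
Product: 34 (4R)-1-[(2R,5S,6E,8S,11R,15R)-5-ethenyl-5,8,11,15,16-pentamethyl-12-methylideneheptadeca-6,16-dien-2-yl]-3,3,4-trimethylcyclohex-1-ene (target), via thionocarbonate 33 (not isolated)
Conditions: Im2C=S, DMAP (cat.), toluene, 80 °C; then P(OMe)3, 110 °C
Reagents that add atoms: none
Why: Corey–Winter olefination in which the cyclic thionocarbonate loses sulfur to phosphite and then CO2 in a syn-elimination to give the vinyl group, with no stereocentre involved and the other alkenes inert.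

**Compound list**
1 | 2-methylcyclohex-2-en-1-one | CC1=CCCCC1=O | starting material
2 | dimethylaluminium (3R)-2,3-dimethylcyclohex-1-en-1-olate | C[C@@H]1CCCC(O[Al](C)C)=C1C | intermediate
3 | (3R)-2,2,3-trimethylcyclohexan-1-one | C[C@@H]1CCCC(=O)C1(C)C | intermediate
4 | (3R)-6-(1-hydroxyethyl)-2,2,3-trimethylcyclohexan-1-one (Li alkoxide in the flask, diastereomer mixture) | CC(O)C1CC[C@@H](C)C(C)(C)C1=O | intermediate
5 | 1-[(4R)-3,3,4-trimethyl-2-oxocyclohexyl]ethyl methanesulfonate | CC(OS(C)(=O)=O)C1CC[C@@H](C)C(C)(C)C1=O | intermediate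
6 | (3R,6E)-6-ethylidene-2,2,3-trimethylcyclohexan-1-one | C/C=C1\CC[C@@H](C)C(C)(C)C1=O | intermediate
7 | (1R,3R,6E)-6-ethylidene-2,2,3-trimethylcyclohexan-1-ol | C/C=C1\CC[C@@H](C)C(C)(C)[C@H]1O | intermediate
8 | (1R,3R,6E)-6-ethylidene-2,2,3-trimethylcyclohexyl 2-(diphenylphosphanyl)benzoate | C/C=C1\CC[C@@H](C)C(C)(C)[C@H]1OC(=O)c2ccccc2P(c3ccccc3)c4ccccc4 | intermediate
9 | 4-bromo-1-(trimethylsilyl)but-1-yne | C[Si](C)(C)C#CCCBr | starting material
10 | [4-(trimethylsilyl)but-3-yn-1-yl]magnesium bromide | C[Si](C)(C)C#CCC[Mg]Br | intermediate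
11 | trimethyl{(5R)-5-[(4R)-3,3,4-trimethylcyclohex-1-en-1-yl]hex-1-yn-1-yl}silane | C[Si](C)(C)C#CCC[C@@H](C)C1=CC(C)(C)[C@H](C)CC1 | intermediate
12 | (4R)-1-[(2R)-hex-5-yn-2-yl]-3,3,4-trimethylcyclohex-1-ene | C#CCC[C@@H](C)C1=CC(C)(C)[C@H](C)CC1 | intermediate
13 | dimethyl{(1E,5R)-2-methyl-5-[(4R)-3,3,4-trimethylcyclohex-1-en-1-yl]hex-1-en-1-yl}alumane | C[Al](C)/C=C(\C)CC[C@@H](C)C1=CC(C)(C)[C@H](C)CC1 | intermediate
14 | (2E,6R)-3-methyl-6-[(4R)-3,3,4-trimethylcyclohex-1-en-1-yl]hept-2-en-1-ol | OC/C=C(\C)CC[C@@H](C)C1=CC(C)(C)[C@H](C)CC1 | intermediate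
15 | [(2R,3R)-3-methyl-3-{(3R)-3-[(4R)-3,3,4-trimethylcyclohex-1-en-1-yl]butyl}oxiran-2-yl]methanol | OC[C@H]1O[C@]1(C)CC[C@@H](C)C2=CC(C)(C)[C@H](C)CC2 | intermediate
16 | (S)-citronellal, (3S)-3,7-dimethyloct-6-enal | O=CC[C@@H](C)CCC=C(C)C | starting material
17 | (3S)-3,7-dimethylocta-1,6-dien-1-yl nonafluorobutane-1-sulfonate (E/Z) | FC(F)(F)C(F)(F)C(F)(F)C(F)(F)S(=O)(=O)OC=C[C@@H](C)CCC=C(C)C | intermediate
18 | (3S)-3,7-dimethyloct-6-en-1-yne | C#C[C@@H](C)CCC=C(C)C | intermediate
19 | trimethyl[(3S)-3,7-dimethyloct-6-en-1-yn-1-yl]silane | C[Si](C)(C)C#C[C@@H](C)CCC=C(C)C | intermediate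
20 | (2E,6S)-2,6-dimethyl-8-(trimethylsilyl)oct-2-en-7-yn-1-ol | C[Si](C)(C)C#C[C@@H](C)CC/C=C(\C)CO | intermediate
21 | [(3S,6E)-8-chloro-3,7-dimethyloct-6-en-1-yn-1-yl]trimethylsilane | C[Si](C)(C)C#C[C@@H](C)CC/C=C(\C)CCl | intermediate
22 | trimethyl[(3S,6R)-3,6,7-trimethyloct-7-en-1-yn-1-yl]silane | C[Si](C)(C)C#C[C@@H](C)CC[C@@H](C)C(C)=C | intermediate
23 | (4R,7S)-4,7-dimethyl-3-methylidene-9-(trimethylsilyl)non-8-yn-1-ol | C[Si](C)(C)C#C[C@@H](C)CC[C@@H](C)C(=C)CCO | intermediate
24 | [(3S,6R)-9-bromo-3,6-dimethyl-7-methylidenenon-1-yn-1-yl]trimethylsilane | C[Si](C)(C)C#C[C@@H](C)CC[C@@H](C)C(=C)CCBr | intermediate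
25 | (2E)-2-methylbut-2-en-1-ol (tiglyl alcohol) | C/C=C(\C)CO | starting material
26 | (2E)-1-chloro-2-methylbut-2-ene (tiglyl chloride) | C/C=C(\C)CCl | intermediate
27 | [(4R,7S)-4,7-dimethyl-3-methylidene-9-(trimethylsilyl)non-8-yn-1-yl]magnesium bromide | C[Si](C)(C)C#C[C@@H](C)CC[C@@H](C)C(=C)CC[Mg]Br | intermediate
28 | trimethyl[(3S,6R,10R)-3,6,10,11-tetramethyl-7-methylidenedodec-11-en-1-yn-1-yl]silane | C[Si](C)(C)C#C[C@@H](C)CC[C@@H](C)C(=C)CC[C@@H](C)C(C)=C | intermediate
29 | (3S,6R,10R)-3,6,10,11-tetramethyl-7-methylidenedodec-11-en-1-yne | C#C[C@@H](C)CC[C@@H](C)C(=C)CC[C@@H](C)C(C)=C | intermediate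
30 | bis(2-methylpropyl)[(1E,3S,6R,10R)-3,6,10,11-tetramethyl-7-methylidenedodeca-1,11-dien-1-yl]alumane | CC(C)C[Al](CC(C)C)/C=C/[C@@H](C)CC[C@@H](C)C(=C)CC[C@@H](C)C(C)=C | intermediate
31 | bis(2-methylpropyl)aluminium alkoxide of 15 | CC(C)C[Al](CC(C)C)OC[C@H]1O[C@]1(C)CC[C@@H](C)C2=CC(C)(C)[C@H](C)CC2 | intermediate
32 | (2S,3R,4E,6S,9R,13R)-3,6,9,13,14-pentamethyl-10-methylidene-3-{(3R)-3-[(4R)-3,3,4-trimethylcyclohex-1-en-1-yl]butyl}pentadeca-4,14-diene-1,2-diol | OC[C@@H](O)[C@@](C)(/C=C/[C@@H](C)CC[C@@H](C)C(=C)CC[C@@H](C)C(C)=C)CC[C@@H](C)C1=CC(C)(C)[C@H](C)CC1 | intermediate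
33 | cyclic thionocarbonate (1,3-dioxolane-2-thione) of diol 32 | S=C1OC[C@@H](O1)[C@@](C)(/C=C/[C@@H](C)CC[C@@H](C)C(=C)CC[C@@H](C)C(C)=C)CC[C@@H](C)C2=CC(C)(C)[C@H](C)CC2 | intermediate
34 | (4R)-1-[(2R,5S,6E,8S,11R,15R)-5-ethenyl-5,8,11,15,16-pentamethyl-12-methylideneheptadeca-6,16-dien-2-yl]-3,3,4-trimethylcyclohex-1-ene (CNP0321027.1) | C=C[C@@](C)(/C=C/[C@@H](C)CC[C@@H](C)C(=C)CC[C@@H](C)C(=C)C)CC[C@@H](C)C1=CC(C)(C)[C@H](C)CC1 | target

**Totals**
Total step count: 19. Longest linear sequence: 10 steps (9→10→11→12→13→14→15→17→18→19; the branch 1→8, then 18 and 19, is also 10).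

**Three steps most likely to fail**

Step 18 (the new step). The alkenyl group may not transfer, or isobutyl/hydride transfer may compete. The fallback sets out from 29 and 15 and uses known chemistry: 29 is lithiated with n-BuLi and treated with Et2AlCl to give the diethyl(alkynyl)alane F1, a reagent type known to open 3,3-disubstituted 2,3-epoxy alcohols at C3 with inversion, which gives the alkynyl diol F2. Hydroxyl-directed trans-hydroalumination of the homopropargylic alcohol (LiAlH4, THF, reflux) then gives the (E)-alkene and the route is rejoined at 32.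

Step 5. The directed syn-SN2′ needs the C–O bond axial, which forces the C3 methyl axial as well, so the reaction may be slow or give ester attack. The fallback sets out from 7: Ir-catalysed transfer vinylation ([Ir(cod)Cl]2, Na2CO3, vinyl acetate, toluene, 100 °C) gives the vinyl ether F3, and heating to 140 °C brings about the suprafacial Claisen rearrangement to the aldehyde F4 with the same (R) centre. NaBH4 gives the alcohol F5, I2/PPh3/imidazole the iodide F6, and lithium acetylide–ethylenediamine in DMSO displaces iodide, so the route is rejoined at 12.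

Step 13. MeMgBr on a trisubstituted allylic chloride may give low SN2′:SN2 ratio or low ee. The fallback sets out from 19: Shi epoxidation of the trisubstituted alkene (ketone enantiomer chosen for the (S)-oxirane) gives the epoxide F7. Me2CuLi opens it at the secondary carbon with inversion to the tertiary alcohol F8, and Burgess dehydration toward a methyl group rejoins the route at 22.

**Further compounds**
F1 | step 18 | diethyl[(3S,6R,10R)-3,6,10,11-tetramethyl-7-methylidenedodec-11-en-1-yn-1-yl]alumane | CC[Al](CC)C#C[C@@H](C)CC[C@@H](C)C(=C)CC[C@@H](C)C(C)=C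
F2 | step 18 | (2S,3R,6S,9R,13R)-3,6,9,13,14-pentamethyl-10-methylidene-3-{(3R)-3-[(4R)-3,3,4-trimethylcyclohex-1-en-1-yl]butyl}pentadec-14-en-4-yne-1,2-diol | OC[C@@H](O)[C@@](C)(C#C[C@@H](C)CC[C@@H](C)C(=C)CC[C@@H](C)C(C)=C)CC[C@@H](C)C1=CC(C)(C)[C@H](C)CC1
F3 | step 5 | (1R,3R,6E)-1-(ethenyloxy)-6-ethylidene-2,2,3-trimethylcyclohexane | C/C=C1\CC[C@@H](C)C(C)(C)[C@H]1OC=C
F4 | step 5 | (3R)-3-[(4R)-3,3,4-trimethylcyclohex-1-en-1-yl]butanal | O=CC[C@@H](C)C1=CC(C)(C)[C@H](C)CC1
F5 | step 5 | (3R)-3-[(4R)-3,3,4-trimethylcyclohex-1-en-1-yl]butan-1-ol | OCC[C@@H](C)C1=CC(C)(C)[C@H](C)CC1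
F6 | step 5 | (4R)-1-[(2R)-4-iodobutan-2-yl]-3,3,4-trimethylcyclohex-1-ene | ICC[C@@H](C)C1=CC(C)(C)[C@H](C)CC1
F7 | step 13 | trimethyl{(3S)-5-[(2S)-3,3-dimethyloxiran-2-yl]-3-methylpent-1-yn-1-yl}silane | C[Si](C)(C)C#C[C@@H](C)CC[C@@H]1OC1(C)C
F8 | step 13 | (3R,6S)-2,3,6-trimethyl-8-(trimethylsilyl)oct-7-yn-2-ol | C[Si](C)(C)C#C[C@@H](C)CC[C@@H](C)C(C)(C)O
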